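The readings were generated by integration on assumed constants, noise included.

**The moment.** I read this flask not at a set hour but at the moment when 50% of both substrates together is converted.

in all of them: reagent 0.156 M

|  | left-handed substrate | right-handed substrate | free catalyst | remark |
|---|---|---|---|---|
| autumn | 0.052 M | 0.052 M | 1.7 mM | run made earlier |
| spring | 0.052 M | 0.052 M | 3.9 mM | run made earlier |
| summer | 0.10 M | 0.10 M | 2.6 mM | run made earlier |
| flask | 0.052 M | 0.052 M | 2.6 mM |  |

| run | time / h | left-handed product / % | left-handed substrate / % |
|---|---|---|---|
| autumn | 0.833 | 14.1 | 36.2 |
| autumn | 1.33 | 19.4 | 30.8 |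
| autumn | 2.50 | 27.3 | 22.9 |
| autumn | 5.00 | 35.8 | 14.8 |
| autumn | 10.0 | 41.5 | 8.9 |
| spring | 0.833 | 26.1 | 24.9 |
| spring | 1.33 | 33.2 | 17.7 |
| spring | 2.50 | 40.4 | 8.1 |
| spring | 5.00 | 46.5 | 3.3 |
| spring | 10.0 | 48.3 | 1.8 |
| summer | 2.00 | 30.3 | 21.6 |
| summer | 4.00 | 36.3 | 12.6 |
| summer | 6.00 | 41.6 | 8.2 |
| summer | 8.00 | 43.6 | 7.9 |
| summer | 10.0 | 44.7 | 5.1 |

(standard deviation of a reading: 0.5 percentage points)

- free catalyst is single-handed; left-handed substrate and right-handed substrate are mirror images of each other, charged as a racemate, each of them at the stated concentration
- what was read earlier has a scatter of 0.5 percentage points, one standard deviation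
- no earlier run changes the charge of reagent; that part of a forecast is a guess

- apparent order in reagent when 50% of the left-handed substrate and right-handed substrate together are converted (percent change of the rate of making left-handed product for one percent more reagent charged)

**What matters.** I follow one free catalyst through its forks: it turns over a substrate, or it is lost. I assume that each turnover uses one reagent and that both branches are first order in [reagent]. No run tests this. [Reagent] then cancels at the fork, so under these assumptions [free catalyst] at a fixed conversion does not shift with the reagent charge. Under the same assumptions, the rate constants and the catalyst charge drop out of the order. The reagent and substrate charges stay in. At the summer substrate charge, with the same reagent charge, my count gives a reagent charge over reagent left at that conversion of 2.79.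

**My reckoning.** In this flask, by my count of one reagent per turnover, the conversion costs 0.0520 M of reagent. The charge of 0.156 M therefore keeps 0.104 M, and my estimate is 1.50. I call this charge over what is left the reagent leverage: with the amount used held fixed, one percent more charged is that many percent more left.

**The forecast.** The forecast says 0.4, because “reagent order looks low and substrate saturation seems likelier”. My estimate is higher.

**The result.** The flask gives 1.5 at the moment asked about, which comes at 9.28 h.

    reagent + free catalyst + right-handed substrate → free catalyst + right-handed product (k = 56.0 L² mol⁻² h⁻¹)
    reagent + free catalyst + left-handed substrate → free catalyst + left-handed product (k = 1700 L² mol⁻² h⁻¹)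
    reagent → decomposition product (k = 0.00130 h⁻¹)
    reagent + free catalyst → spent catalyst (k = 1.30 L mol⁻¹ h⁻¹)

Per free catalyst, with [reagent] and [left-handed substrate] as charged, making left-handed product runs at 14 h⁻¹, much faster than loss to spent catalyst at 0.20 h⁻¹. Both steps contain [reagent] once. The leverage is 1.50 at 50% conversion. At 12.0 h, after the moment asked about, the flask keeps 63% of its reagent, so charge over reagent left reads 1.59 there.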